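Ring B is closed last through the C6–C7 bond (drimane numbering). The key step exploits the C3 ketone/C4 gem-dimethyl/C5 array of ring A: in the precursor C6 is the methylene of a cyclopropane fused across C4–C5, and C9 carries a 2-(phenylsulfonylmethyl)allyl unit whose two CH2 termini become C7 and C12. A stannyl radical at the C3 carbonyl opens the strained C4–C6 bond; the freed C6 radical closes 6-endo onto C7 and ejects the sulfonyl radical, leaving the C8=C12 methylene, while the C3/C4 tin enolate formed in the same event is C-methylated to the gem-dimethyl group. C9 and C10 are set beforehand on a butyrolactone template.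

Key step: step 11

Remark: drimane numbering is used throughout (C1–C10 decalin carbons, C11 = OCH2 on C9, C12 = exocyclic CH2 on C8); compounds 1, 2, 6 and 23 are taken as commercial.

Step 1
Reactants: 1 furan-2(5H)-one; 2 isopropenylboronic acid pinacol ester
Product: 3 (R)-4-(prop-1-en-2-yl)dihydrofuran-2(3H)-one
Conditions: [Rh(OH)((R)-BINAP)]2 (3 mol % Rh), dioxane/H2O (10:1), 60 °C
Reagents that add atoms: none
Why: Hayashi–Miyaura rhodium-catalysed asymmetric 1,4-addition of the alkenyl group to the butenolide; the (R)-BINAP complex should deliver the isopropenyl group to the enantioface that gives R at the future C9, as predicted by the usual enantioface model for cyclic enones and unsaturated lactones.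

Step 2
Reactants: 3 (R)-4-(prop-1-en-2-yl)dihydrofuran-2(3H)-one
Product: 5 (3S,4R)-3-methyl-4-(prop-1-en-2-yl)dihydrofuran-2(3H)-one, via lithium enolate 4 (not isolated)
Conditions: LiN(i-Pr)2, THF, −78 °C; then MeI, −78 to −40 °C
Reagents that add atoms: iodomethane (CI)
Why: Lactone enolate alkylation, in which the methyl group should enter trans to the isopropenyl group; this centre (future C10) is made planar again in step 4, so its configuration here is not critical.

Step 3
Reactants: 6 pent-1-en-3-one (ethyl vinyl ketone)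
Product: 8 2-ethyl-2-(2-iodoethyl)-1,3-dioxolane, via silyl enol ether 7 (not isolated)
Conditions: NaI, Me3SiCl, MeCN, −20 to 0 °C; then ethylene glycol, 0 to 23 °C
Reagents that add atoms: sodium iodide ([Na+].[I-]); ethylene glycol (OCCO)
Why: Conjugate addition of Me3SiI made in the flask to the enone gives the β-iodo silyl enol ether, which is ketalised in the same pot, a known one-pot route to masked β-iodo ketones.

Step 4
Reactants: 5 (3S,4R)-3-methyl-4-(prop-1-en-2-yl)dihydrofuran-2(3H)-one; 8 2-ethyl-2-(2-iodoethyl)-1,3-dioxolane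
Product: 10 (3S,4S)-3-[2-(2-ethyl-1,3-dioxolan-2-yl)ethyl]-3-methyl-4-(prop-1-en-2-yl)dihydrofuran-2(3H)-one, via lithium enolate 9 (not isolated)
Conditions: LiN(i-Pr)2, THF, −78 °C; then 8, DMPU, −78 to −20 °C
Reagents that add atoms: none
Why: SN2 alkylation of the tetrasubstituted lactone enolate on the face anti to the neighbouring isopropenyl group, so the quaternary C10 should carry its methyl cis and its C1 chain trans to the isopropenyl group, which is the C9/C10 relationship of the target.

Step 5
Reactants: 10 (3S,4S)-3-[2-(2-ethyl-1,3-dioxolan-2-yl)ethyl]-3-methyl-4-(prop-1-en-2-yl)dihydrofuran-2(3H)-one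
Product: 12 (2S,3S)-3-[(tert-butyldiphenylsilyloxy)methyl]-2-[2-(2-ethyl-1,3-dioxolan-2-yl)ethyl]-N-methoxy-N,2,4-trimethylpent-4-enamide, via hydroxy amide 11 (not isolated)
Conditions: MeNH(OMe)·HCl, i-PrMgCl, THF, −20 to 0 °C; aqueous NH4Cl work-up; then t-BuPh2SiCl, imidazole, CH2Cl2, 23 °C
Reagents that add atoms: N,O-dimethylhydroxylamine hydrochloride (CNOC.Cl); tert-butyl(chloro)diphenylsilane (CC(C)(C)[Si](Cl)(c1ccccc1)c1ccccc1)
Why: Aminolysis of the lactone by the magnesium amide gives the Weinreb amide at C5 and frees the C11 hydroxyl, which is silylated at once to prevent relactonisation; no stereocentre is touched.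

Step 6
Reactants: 12 Weinreb amide silyl ether
Product: 13 (2S,3S)-3-[(tert-butyldiphenylsilyloxy)methyl]-2-[2-(2-ethyl-1,3-dioxolan-2-yl)ethyl]-2,4-dimethylpent-4-enal
Conditions: i-Bu2AlH, THF, −78 °C; aqueous potassium sodium tartrate work-up
Reagents that add atoms: none
Why: Weinreb amide reduction stops at the aldehyde through the chelated tetrahedral intermediate, and the α-quaternary aldehyde cannot epimerise.

Step 7
Reactants: 13 ketal aldehyde
Product: 15 (R)-4-[(S)-1-(tert-butyldiphenylsilyloxy)-3-methylbut-3-en-2-yl]-2,4-dimethylcyclohex-2-en-1-one, via keto aldehyde 14 (not isolated)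
Conditions: PPTS, THF/H2O (4:1), 60 °C; then KOH (0.5 equiv), MeOH, 23 °C
Reagents that add atoms: water (O)
Why: Mild ketal hydrolysis (spares the isopropenyl group) followed by intramolecular aldol condensation of C4 onto the non-enolisable C5 aldehyde, a Robinson-type ring closure that builds ring A; only the six-membered closure is possible and the C11 oxygen is already protected, so no oxa-Michael addition to the new enone can occur.

Step 8
Reactants: 15 ring A enone
Product: 16 (1S,5R,6S)-5-[(S)-1-(tert-butyldiphenylsilyloxy)-3-methylbut-3-en-2-yl]-1,5-dimethylbicyclo[4.1.0]heptan-2-one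
Conditions: Me3S(O)I, NaH, DMSO, 23 to 50 °C
Reagents that add atoms: trimethylsulfoxonium iodide (C[S+](C)(C)=O.[I-])
Why: Corey–Chaykovsky cyclopropanation: the ylide should add to C5 on the face of the C10 methyl (anti to the branched C9 substituent), and the 3-exo closure onto C4 is necessarily cis, which sets C5 and places C6 cis to the C10 methyl.

Step 9
Reactants: 16 cyclopropyl ketone
Product: 17 (1S,5R,6S)-5-[(R)-1-(tert-butyldiphenylsilyloxy)-3-(chloromethyl)but-3-en-2-yl]-1,5-dimethylbicyclo[4.1.0]heptan-2-one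
Conditions: Ca(OCl)2, CO2 (solid), CH2Cl2/H2O, 0 °C
Reagents that add atoms: calcium hypochlorite ([Ca+2].[O-]Cl.[O-]Cl)
Why: Ene-type allylic chlorination of the isopropenyl group by HOCl (chlorine on the terminal CH2, proton lost from the methyl), which gives the 2-(chloromethyl)allyl unit and touches no stereocentre.

Step 10
Reactants: 17 allylic chloride
Product: 18 (1S,5R,6S)-5-[(R)-1-(tert-butyldiphenylsilyloxy)-3-(phenylsulfonylmethyl)but-3-en-2-yl]-1,5-dimethylbicyclo[4.1.0]heptan-2-one
Conditions: PhSO2Na, NaI (cat.), DMF, 23 °C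
Reagents that add atoms: sodium benzenesulfinate ([Na+].[O-]S(=O)c1ccccc1)
Why: SN2 S-alkylation of the sulfinate by the primary allylic chloride installs the radical leaving group.

Step 11
Reactants: 18 cyclopropyl ketone allyl sulfone
Product: 21 (5S,9S,10R)-11-(tert-butyldiphenylsilyloxy)drim-8(12)-en-3-one, via tin enolate 19 (not isolated), via lithium enolate 20 (not isolated)
Conditions: (Bu3Sn)2 (1.1 equiv), Bu3SnH (5 mol %), AIBN (10 mol %), PhH, 80 °C; then MeLi (2.2 equiv), THF, −78 to 0 °C; then MeI, DMPU, −78 to 23 °C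
Reagents that add atoms: iodomethane (CI)
Why: A tributylstannyl radical adds reversibly to the C3 carbonyl oxygen, and the resulting O-stannyl ketyl undergoes cyclopropylcarbinyl fragmentation of the external C4–C6 bond (the bond aligned with the ketyl orbital), which releases ring strain and gives the C3/C4 tin enolate 19 together with the primary C6 radical; this radical adds to C7, the CH2 terminus of the 2-(phenylsulfonylmethyl)allyl group, the tertiary C8 radical ejects PhSO2•, and PhSO2• regenerates the stannyl radical from Bu3Sn–SnBu3. The closest known reaction types are the stannyl-ketyl ring opening of cyclopropyl ketones with cyclisation of the ring-opened radical and alkylation of the tin enolate, and radical allylation by addition–fragmentation of allyl sulfones. Ring B closes in the 6-endo-trig mode through a chair in which the C5–C6 and C10–C9 bonds are both equatorial on ring A, so the ring fusion should be trans; the closure forms no new stereocentre, C5, C9 and C10 being carried over from 18, and methylation of lithium enolate 20 at C4 creates a non-stereogenic gem-dimethyl carbon. The selectivity needed is 6-endo over 5-exo attack, secured because C8 is fully substituted (5-exo would build a quaternary centre in a trans-hydrindane) and because only attack at C7 leads to the irreversible loss of the sulfonyl radical. As C7 and C12 are equivalent CH2 groups on C8 the methylene position is unambiguous, and as no stoichiometric tin hydride is present the C6 radical should not be reduced before it cyclises and the regiodefined enolate should survive until MeLi and MeI are added.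

Step 12
Reactants: 21 silyl ether
Product: 22 (5S,9S,10R)-11-hydroxydrim-8(12)-en-3-one
Conditions: Bu4NF, THF, 23 °C
Reagents that add atoms: none
Why: Fluoride-mediated silyl ether cleavage; the ketone is still saturated, so the freed C11 hydroxyl has no enone to add to.

Step 13
Reactants: 22 (5S,9S,10R)-11-hydroxydrim-8(12)-en-3-one; 23 isofraxidin (7-hydroxy-6,8-dimethoxy-2H-chromen-2-one)
Product: 24 7-{[(5S,9S,10R)-3-oxodrim-8(12)-en-11-yl]oxy}-6,8-dimethoxy-2H-chromen-2-one
Conditions: PPh3, DIAD, THF, 0 to 23 °C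
Reagents that add atoms: none
Why: Mitsunobu etherification, in which the acidic 7-OH of the coumarin displaces the activated primary C11 oxygen; no stereocentre is involved.

Step 14
Reactants: 24 saturated ketone
Product: 25 7-{[(5S,9S,10R)-3-oxodrima-1,8(12)-dien-11-yl]oxy}-6,8-dimethoxy-2H-chromen-2-one (CNP0227866.1)
Conditions: IBX, DMSO, 75 °C
Reagents that add atoms: none
Why: IBX dehydrogenation of the ketone, regiospecific for C1=C2 because C4 is quaternary and only C2 carries α-hydrogens, as is usual for 4,4-dimethyl-3-keto terpenoids; the coumarin and the exocyclic methylene should be inert.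

Compound list
1 | furan-2(5H)-one | O=C1C=CCO1 | starting material
2 | 4,4,5,5-tetramethyl-2-(prop-1-en-2-yl)-1,3,2-dioxaborolane | CC(=C)B1OC(C)(C)C(C)(C)O1 | starting material
3 | (R)-4-(prop-1-en-2-yl)dihydrofuran-2(3H)-one | O=C1C[C@H](C(C)=C)CO1 | intermediate
4 | lithium enolate of 3 | [Li+].[O-]C1=C[C@H](C(C)=C)CO1 | intermediate
5 | (3S,4R)-3-methyl-4-(prop-1-en-2-yl)dihydrofuran-2(3H)-one | O=C1[C@@H](C)[C@H](C(C)=C)CO1 | intermediate
6 | pent-1-en-3-one | C=CC(=O)CC | starting material
7 | (Z)-1-iodo-3-(trimethylsilyloxy)pent-2-ene | CC/C(O[Si](C)(C)C)=C/CI | intermediate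
8 | 2-ethyl-2-(2-iodoethyl)-1,3-dioxolane | CCC1(CCI)OCCO1 | intermediate
9 | lithium enolate of 5 | [Li+].[O-]C1=C(C)[C@H](C(C)=C)CO1 | intermediate
10 | (3S,4S)-3-[2-(2-ethyl-1,3-dioxolan-2-yl)ethyl]-3-methyl-4-(prop-1-en-2-yl)dihydrofuran-2(3H)-one | O=C1[C@@](C)(CCC2(CC)OCCO2)[C@H](C(C)=C)CO1 | intermediate
11 | (2S,3S)-2-[2-(2-ethyl-1,3-dioxolan-2-yl)ethyl]-3-(hydroxymethyl)-N-methoxy-N,2,4-trimethylpent-4-enamide | CON(C)C(=O)[C@@](C)(CCC1(CC)OCCO1)[C@H](C(C)=C)CO | intermediate
12 | (2S,3S)-3-[(tert-butyldiphenylsilyloxy)methyl]-2-[2-(2-ethyl-1,3-dioxolan-2-yl)ethyl]-N-methoxy-N,2,4-trimethylpent-4-enamide | CON(C)C(=O)[C@@](C)(CCC1(CC)OCCO1)[C@H](C(C)=C)CO[Si](c1ccccc1)(c1ccccc1)C(C)(C)C | intermediate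
13 | (2S,3S)-3-[(tert-butyldiphenylsilyloxy)methyl]-2-[2-(2-ethyl-1,3-dioxolan-2-yl)ethyl]-2,4-dimethylpent-4-enal | O=C[C@@](C)(CCC1(CC)OCCO1)[C@H](C(C)=C)CO[Si](c1ccccc1)(c1ccccc1)C(C)(C)C | intermediate
14 | (2S,3S)-3-[(tert-butyldiphenylsilyloxy)methyl]-2,4-dimethyl-2-(3-oxopentyl)pent-4-enal | O=C[C@@](C)(CCC(=O)CC)[C@H](C(C)=C)CO[Si](c1ccccc1)(c1ccccc1)C(C)(C)C | intermediate
15 | (R)-4-[(S)-1-(tert-butyldiphenylsilyloxy)-3-methylbut-3-en-2-yl]-2,4-dimethylcyclohex-2-en-1-one | O=C1CC[C@](C)(C=C1C)[C@H](C(C)=C)CO[Si](c1ccccc1)(c1ccccc1)C(C)(C)C | intermediate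
16 | (1S,5R,6S)-5-[(S)-1-(tert-butyldiphenylsilyloxy)-3-methylbut-3-en-2-yl]-1,5-dimethylbicyclo[4.1.0]heptan-2-one | O=C1CC[C@@](C)([C@H](C(C)=C)CO[Si](c3ccccc3)(c3ccccc3)C(C)(C)C)[C@@H]2C[C@]12C | intermediate
17 | (1S,5R,6S)-5-[(R)-1-(tert-butyldiphenylsilyloxy)-3-(chloromethyl)but-3-en-2-yl]-1,5-dimethylbicyclo[4.1.0]heptan-2-one | O=C1CC[C@@](C)([C@H](C(CCl)=C)CO[Si](c3ccccc3)(c3ccccc3)C(C)(C)C)[C@@H]2C[C@]12C | intermediate
18 | (1S,5R,6S)-5-[(R)-1-(tert-butyldiphenylsilyloxy)-3-(phenylsulfonylmethyl)but-3-en-2-yl]-1,5-dimethylbicyclo[4.1.0]heptan-2-one | O=C1CC[C@@](C)([C@H](C(CS(=O)(=O)c4ccccc4)=C)CO[Si](c3ccccc3)(c3ccccc3)C(C)(C)C)[C@@H]2C[C@]12C | intermediate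
19 | tributylstannyl C3=C4 enol ether of the ring-closed 4-methyl ketone (11-silyloxy-drim-8(12)-ene skeleton lacking one C4 methyl) | C=C1CC[C@@H]2C(C)=C(O[Sn](CCCC)(CCCC)CCCC)CC[C@@]2(C)[C@H]1CO[Si](c1ccccc1)(c1ccccc1)C(C)(C)C | intermediate
20 | lithium C3=C4 enolate corresponding to 19 | [Li+].C=C1CC[C@@H]2C(C)=C([O-])CC[C@@]2(C)[C@H]1CO[Si](c1ccccc1)(c1ccccc1)C(C)(C)C | intermediate
21 | (5S,9S,10R)-11-(tert-butyldiphenylsilyloxy)drim-8(12)-en-3-one | C=C1CC[C@@H]2C(C)(C)C(=O)CC[C@@]2(C)[C@H]1CO[Si](c1ccccc1)(c1ccccc1)C(C)(C)C | intermediate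
22 | (5S,9S,10R)-11-hydroxydrim-8(12)-en-3-one | C=C1CC[C@@H]2C(C)(C)C(=O)CC[C@@]2(C)[C@H]1CO | intermediate
23 | isofraxidin (7-hydroxy-6,8-dimethoxy-2H-chromen-2-one) | COc1cc2ccc(=O)oc2c(OC)c1O | starting material
24 | 7-{[(5S,9S,10R)-3-oxodrim-8(12)-en-11-yl]oxy}-6,8-dimethoxy-2H-chromen-2-one | C=C1CC[C@@H]2C(C)(C)C(=O)CC[C@@]2(C)[C@H]1COc1c(OC)cc2ccc(=O)oc2c1OC | intermediate
25 | 7-{[(5S,9S,10R)-3-oxodrima-1,8(12)-dien-11-yl]oxy}-6,8-dimethoxy-2H-chromen-2-one | C=C1CC[C@@H]2C(C)(C)C(=O)C=C[C@@]2(C)[C@H]1COc1c(OC)cc2ccc(=O)oc2c1OC | target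

Total step count: 14. Longest linear sequence: 13 steps (steps 1, 2 and 4 to 14; step 3 prepares the alkylating agent).

Steps most likely to fail

1. Step 11. The stannyl radical may not engage the hindered C3 carbonyl well enough to sustain the chain. The ring-opened C6 radical may also be diverted (1,5-hydrogen transfer from C11, 5-exo closure) before it reaches C7, and the tin enolate may be protonated before C-methylation. The fallback sets out from 18 and returns at 21, and separates ring opening, radical generation and methylation. Homo-conjugate opening of the cyclopropyl ketone with Me3SiI (Me3SiCl, NaI, MeCN, −20 °C) would give the iodomethyl silyl enol ether F1, in which the C3/C4 enol ether is fixed without any radical step. Iodine-atom abstraction from F1 ((Bu3Sn)2, hν, PhH, 80 °C) would then start the addition–fragmentation closure from an ordinary primary alkyl iodide and give the ring-closed silyl enol ether F2. Cleavage of F2 with MeLi and C-methylation with MeI would give 21.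

2. Step 8. Michael addition of the sulfoxonium ylide to C5 may be too slow, because the enone is α-methylated and C5 adjoins the quaternary C10, so that enolisation or recovery of 15 prevails. The fallback sets out from 15 and returns at 16. 1,3-Dipolar cycloaddition of diazomethane (Et2O, 0 to 23 °C) to the enone, carbon to C5 and nitrogen to C4, on the same face as planned for the ylide, would give the 1-pyrazoline F3. This cannot tautomerise because C4 is quaternary; photolysis (350 nm, PhH) would extrude nitrogen and give 16.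

3. Step 4. SN2 alkylation of the hindered tetrasubstituted enolate may lose to E2 elimination of HI from 8 or to proton transfer, leaving 5 unchanged. The fallback sets out from 5 and returns at 10, and forms the C10–C1 bond by conjugate addition instead. Lactone 5 would be converted (LiN(i-Pr)2, t-BuMe2SiCl, DMPU, THF, −78 °C) to the silyl ketene acetal F4. Mukaiyama–Michael addition of F4 to ethyl vinyl ketone 6 (TiCl4, CH2Cl2, −78 °C), again anti to the isopropenyl group, would give the keto lactone F5. Ketalisation of F5 (ethylene glycol, PPTS, PhH, reflux with water removal) would give 10.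

Further compounds
F1 | step 11 | iodomethyl silyl enol ether: (3S,4S)-4-[(R)-1-(tert-butyldiphenylsilyloxy)-3-(phenylsulfonylmethyl)but-3-en-2-yl]-3-(iodomethyl)-2,4-dimethyl-1-(trimethylsilyloxy)cyclohex-1-ene skeleton | C[Si](C)(C)OC1=C(C)[C@@H](CI)[C@@](C)(CC1)[C@H](C(CS(=O)(=O)c1ccccc1)=C)CO[Si](c1ccccc1)(c1ccccc1)C(C)(C)C
F2 | step 11 | ring-closed trimethylsilyl C3=C4 enol ether (silicon analogue of 19) | C=C1CC[C@@H]2C(C)=C(O[Si](C)(C)C)CC[C@@]2(C)[C@H]1CO[Si](c1ccccc1)(c1ccccc1)C(C)(C)C
F3 | step 8 | 1-pyrazoline from 15 and diazomethane (CH2 on C5, N on C4, cis-fused) | O=C1CC[C@@](C)([C@H](C(C)=C)CO[Si](c3ccccc3)(c3ccccc3)C(C)(C)C)[C@@H]2CN=N[C@]12C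
F4 | step 4 | tert-butyldimethylsilyl ketene acetal of 5 | CC(C)(C)[Si](C)(C)OC1=C(C)[C@H](C(C)=C)CO1
F5 | step 4 | (3S,4S)-3-methyl-3-(3-oxopentyl)-4-(prop-1-en-2-yl)dihydrofuran-2(3H)-one | O=C1[C@@](C)(CCC(=O)CC)[C@H](C(C)=C)CO1
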